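The numbers of this flask are invented; the flask was simulated.

Do not assume that a charged free base takes up the acid set free; reckon first who gets it.

    electrophile + nucleophile ⇌ acid set free + product (K1 = 0.89, k1 = 1.86 × 10⁻⁴ /M/s)
    nucleophile + acid set free ⇌ protonated nucleophile, settled at all times (K2 = 9710 /M)
    acid set free + free base ⇌ salt of the base (K3 = 33.0 /M, k3 = 0.00128 /M/s)

- west: electrophile 0.20 M; nucleophile 1.50 equiv; free base 0.450 equiv; time 15 h
- east: electrophile 0.20 M; nucleophile 1.50 equiv; free base 0.300 equiv; time 15 h

- part of the electrophile that has reacted at the end, west
- part of the electrophile that has reacted at the end, east
- what raising the equivalents of free base from its lowest to its highest value here does to the part of the electrophile that has reacted (changes below 5 percentage points count as none) (no change / it rises / it falls)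

Who gets the acid? Take west, the richer in base, with half of the electrophile reacted. Step 2 at balance then holds the acid set free near 1.03 × 10⁻⁴ M. Divide the forward rate of salt formation by the rate of step 1 and time drops out: at that moment the free base takes up acid at 0.638 % of the rate at which step 1 sets it free. The way back of step 1 runs at 0.116 % of its forward rate, so set both aside.

What does a product cost, then? One nucleophile reacts and a second takes the acid, so charge two per electrophile. Dividing the equivalents of nucleophile by this cost gives the ceiling, 75.0 %, the part of the electrophile that the nucleophile, here the limiting reagent, can pay for at that cost.

How near does the time come? Form the clock, rate constant times electrophile charge times time: 2.01. Let E be the exponential of (two minus the nucleophile equivalents) times the clock, 2.73. Integrating step 1 gives the reacted part as ceiling times (E minus one) over (E minus ceiling): by my hand, 65.5 % in either flask.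

The forecast says 65.8 % for west (63 % to 69 %), 65.6 % for east (63 % to 68 %) and no change, with “the base nearly a spectator at either loading”.

The simulation gives 65.5 % for west, 65.5 % for east and no change, a change of 0.015 percentage points. At 150 h, west stands at 75.2 %, against the ceiling of 75.0 %. Now take a neighbouring flask, which is west with 0.600 equiv of nucleophile. Its ceiling is 30.0 %, its E is 16.6, and the same formula gives 28.7 %. In the simulated neighbouring flask, 28.9 % has reacted at 15.0 h, with 5.3 % of its nucleophile still unbound.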